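The five-membered ring (C1–C5) of the cis-fused hydroazulene carries oxygen on C2 and C4, either side of the C3 methylene: with C2 as a ketone this is an aldol retron. Everything rests on the C3–C4 disconnection: the methyl enolate of an acetyl group on quaternary C1 adds to an isopropyl ketone (C4) on C5, closing the cyclopentane and creating the tertiary carbinol stereocentre in one operation. The precursor is a cis-1,7-diacyl cycloheptene carrying the C6 trimethoxybenzoate; its C1, C5 and C6 centres come from one chiral-pool carbinol through a chelated dianionic Ireland–Claisen rearrangement, followed by ring-closing metathesis and Wacker oxidation.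

Key step: step 11

Remark: carbons are labelled as in the daucane skeleton and keep their labels in all intermediates: C1 methyl-bearing ring-fusion carbon, C2 angeloyloxy carbon, C3 CH2, C4 isopropyl carbinol, C5 ring-fusion CH, C6 aroyloxy carbon, C7 CH2, C8(CH3)=C9H, C10 CH2. Compounds 1, 5, 11 and 20 and all unnumbered reagents are assumed to be commercial.

Step 1
Reactants: 1 but-2-yn-1-ol
Product: 3 (Z)-3-iodobut-2-en-1-ol, via cyclic vinylalanate 2 (not isolated)
Conditions: Red-Al, THF, 0 °C to rt; then I2, THF, −78 to 0 °C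
Reagents that add atoms: iodine, II
Why: Hydroxyl-directed trans-hydroalumination of the propargylic alcohol puts aluminium on C3 in a five-membered alanate, and iodinolysis with retention gives the Z-iodide (alkyne hydrometalation–iodination).

Step 2
Reactants: 3 (Z)-3-iodobut-2-en-1-ol
Product: 4 (Z)-3-methylhexa-2,5-dien-1-ol
Conditions: Pd(PPh3)4 (5 mol %), CuI (10 mol %), DMF, 40 °C
Reagents that add atoms: allyltributylstannane, C=CC[Sn](CCCC)(CCCC)CCCC
Why: Stille cross-coupling of the vinyl iodide proceeds with retention of olefin geometry and tolerates the free alcohol, so the allyl group ends cis to CH2OH.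

Step 3
Reactants: 5 ethyl (S)-4-chloro-3-hydroxybutanoate
Product: 6 ethyl (S)-2-(oxiran-2-yl)acetate
Conditions: Ag2O, MeCN, 60 °C
Reagents that add atoms: none
Why: Silver-assisted intramolecular Williamson etherification closes the epoxide without strong base, which avoids β-elimination to the crotonate and does not touch the carbinol stereocentre.

Step 4
Reactants: 6 ethyl (S)-2-(oxiran-2-yl)acetate
Product: 7 ethyl (R)-3-hydroxy-5-methylhex-5-enoate
Conditions: CuI (10 mol %), THF, −40 °C; aqueous work-up
Reagents that add atoms: isopropenylmagnesium bromide, CC(=C)[Mg]Br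
Why: Copper-catalysed Grignard opening of the terminal epoxide (SN2 at CH2) should outrun ester addition at −40 °C and leaves the stereocentre unchanged (the descriptor becomes R only through the priority change).

Step 5
Reactants: 7 ethyl (R)-3-hydroxy-5-methylhex-5-enoate; 4 (Z)-3-methylhexa-2,5-dien-1-ol
Product: 8 (2Z)-3-methylhexa-2,5-dien-1-yl (3R)-3-hydroxy-5-methylhex-5-enoate
Conditions: Otera distannoxane catalyst (5 mol %), toluene, reflux, EtOH distilled off
Reagents that add atoms: none
Why: Neutral tin-catalysed transesterification exchanges ethanol for the primary allylic alcohol without dehydrating or racemising the β-hydroxy ester.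

Step 6
Reactants: 8 (2Z)-3-methylhexa-2,5-dien-1-yl (3R)-3-hydroxy-5-methylhex-5-enoate
Product: 10 (2R,3R)-3-hydroxy-5-methyl-2-[(3S)-3-methylhexa-1,5-dien-3-yl]hex-5-enoic acid, via chelated dilithium dianion 9 (not isolated)
Conditions: LDA (2.3 equiv), THF, −78 °C, then 50 °C; 1 M HCl
Reagents that add atoms: none
Why: Dianionic Ireland–Claisen rearrangement: the lithium-chelated enolate (enolate oxygen cis to C6) reacts through a chair on the face anti to the C7 chain (Fráter–Seebach-type induction, setting C5), and the Z olefin places the allyl group axial, which fixes quaternary C1 relative to C5.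

Step 7
Reactants: 10 (2R,3R)-3-hydroxy-5-methyl-2-[(3S)-3-methylhexa-1,5-dien-3-yl]hex-5-enoic acid; 11 3,4,5-trimethoxybenzoyl chloride
Product: 12 (2R,3R)-5-methyl-2-[(3S)-3-methylhexa-1,5-dien-3-yl]-3-[(3,4,5-trimethoxybenzoyl)oxy]hex-5-enoic acid
Conditions: pyridine, DMAP (cat.), CH2Cl2, 0 °C to rt; then aq NaHCO3/THF, acidify
Reagents that add atoms: none
Why: DMAP-catalysed O-acylation of the secondary alcohol; the mixed anhydride formed at the carboxyl group is cleaved again in the bicarbonate work-up.

Step 8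
Reactants: 12 (2R,3R)-5-methyl-2-[(3S)-3-methylhexa-1,5-dien-3-yl]-3-[(3,4,5-trimethoxybenzoyl)oxy]hex-5-enoic acid
Product: 14 (4R,5R)-2,7-dimethyl-4-[(3S)-3-methylhexa-1,5-dien-3-yl]-3-oxooct-7-en-5-yl 3,4,5-trimethoxybenzoate, via acid chloride 13 (not isolated)
Conditions: (COCl)2, DMF (cat.), CH2Cl2, 0 °C to rt; concentrate; i-PrMgCl (1.05 equiv), CuI (10 mol %), THF, −78 °C
Reagents that add atoms: isopropylmagnesium chloride, CC(C)[Mg]Cl
Why: Acid chloride formation followed by copper-catalysed Grignard acylation should stop at the hindered ketone and leave the aryl ester and the C5 stereocentre intact at −78 °C.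

Step 9
Reactants: 14 (4R,5R)-2,7-dimethyl-4-[(3S)-3-methylhexa-1,5-dien-3-yl]-3-oxooct-7-en-5-yl 3,4,5-trimethoxybenzoate
Product: 15 (1R,6S,7R)-6-ethenyl-3,6-dimethyl-7-(2-methylpropanoyl)cyclohept-3-en-1-yl 3,4,5-trimethoxybenzoate
Conditions: Hoveyda–Grubbs II (5 mol %), toluene (5 mM), 80 °C
Reagents that add atoms: none
Why: Ring-closing metathesis: ruthenium loads on the unhindered allyl group and can only close onto the methallyl group, giving the trisubstituted cycloheptene, while the neopentyl vinyl group is a poor metathesis partner.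

Step 10
Reactants: 15 (1R,6S,7R)-6-ethenyl-3,6-dimethyl-7-(2-methylpropanoyl)cyclohept-3-en-1-yl 3,4,5-trimethoxybenzoate
Product: 16 (1R,6R,7R)-6-acetyl-3,6-dimethyl-7-(2-methylpropanoyl)cyclohept-3-en-1-yl 3,4,5-trimethoxybenzoate
Conditions: PdCl2 (10 mol %), CuCl (30 mol %), O2 (1 atm), DMF/H2O 7:1, rt
Reagents that add atoms: water, O
Why: Tsuji–Wacker oxidation with Markovnikov hydroxypalladation converts the only monosubstituted olefin into the methyl ketone; the trisubstituted ring olefin should not react.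

Step 11
Reactants: 16 (1R,6R,7R)-6-acetyl-3,6-dimethyl-7-(2-methylpropanoyl)cyclohept-3-en-1-yl 3,4,5-trimethoxybenzoate
Product: 18 (3S,3aR,4R,8aR)-3-hydroxy-6,8a-dimethyl-1-oxo-3-(propan-2-yl)-1,2,3,3a,4,5,8,8a-octahydroazulen-4-yl 3,4,5-trimethoxybenzoate, via lithium enolate 17 (not isolated)
Conditions: LiHMDS (1.05 equiv), THF, −78 °C, 30 min; AcOH/THF, −78 °C
Reagents that add atoms: none
Why: LiHMDS removes a proton from the acetyl methyl group (C3), the only unhindered α-position because C1 is quaternary and the isobutyryl ketone has only two hindered tertiary α-hydrogens, and lithium enolate 17 adds through C3 to the C4 carbonyl. The closest known reaction type is the intramolecular aldol addition of 1,4-diketones to 3-hydroxycyclopentanones. The cyclopentane closes in the 5-(enolendo)-exo-trig mode, formally disfavoured by Baldwin's rules but the routine mode of 1,4-diketone aldolisation, and the cis ring fusion follows from the cis acyl groups on C1 and C5. The new stereocentre C4 is under substrate control: the isopropyl group should take the face of H-5, away from C6 and its aroyloxy group, so that the oxygen ends cis to C6, an arrangement also favoured by lithium chelation to the ester. The step needs regioselective kinetic enolisation and must avoid β-elimination of the C6 benzoate, retro-aldol cleavage and dehydration; the hindered C5–H, one equivalent of base at −78 °C and a cold acidic quench should secure this.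

Step 12
Reactants: 18 (3S,3aR,4R,8aR)-3-hydroxy-6,8a-dimethyl-1-oxo-3-(propan-2-yl)-1,2,3,3a,4,5,8,8a-octahydroazulen-4-yl 3,4,5-trimethoxybenzoate
Product: 19 (1S,3S,3aR,4R,8aR)-1,3-dihydroxy-6,8a-dimethyl-3-(propan-2-yl)-1,2,3,3a,4,5,8,8a-octahydroazulen-4-yl 3,4,5-trimethoxybenzoate
Conditions: (R)-2-methyl-CBS-oxazaborolidine (1 equiv), catecholborane, toluene, −78 to −40 °C; MeOH, aqueous work-up
Reagents that add atoms: none
Why: Corey–Bakshi–Shibata reduction under reagent control: the catalyst distinguishes quaternary C1 from the C3 methylene, and the (R)-catalyst should deliver hydride to give the (S)-carbinol cis to the C4 hydroxyl, while catecholborane spares olefin and ester.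

Step 13
Reactants: 19 (1S,3S,3aR,4R,8aR)-1,3-dihydroxy-6,8a-dimethyl-3-(propan-2-yl)-1,2,3,3a,4,5,8,8a-octahydroazulen-4-yl 3,4,5-trimethoxybenzoate; 20 angelic acid
Product: 22 CNP0112256.1 (1S,3S,3aR,4R,8aR)-3-hydroxy-6,8a-dimethyl-1-[(2Z)-2-methylbut-2-enoyloxy]-3-(propan-2-yl)-1,2,3,3a,4,5,8,8a-octahydroazulen-4-yl 3,4,5-trimethoxybenzoate, via mixed anhydride 21 (not isolated)
Conditions: 20, 2,4,6-trichlorobenzoyl chloride, Et3N, toluene, rt; then 19, 80 °C (no DMAP)
Reagents that add atoms: none
Why: Yamaguchi esterification through the trichlorobenzoyl mixed anhydride should acylate the secondary C2 hydroxyl selectively over the tertiary one and, without DMAP, keep the Z geometry of the angelate.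

Compound list
1 | but-2-yn-1-ol | CC#CCO | starting material
2 | sodium 2,2-bis(2-methoxyethoxy)-3-methyl-2,5-dihydro-1,2-oxaaluminol-2-uide (cyclic vinylalanate) | [Na+].COCCO[Al-]1(OCCOC)OCC=C1C | intermediate (not isolated)
3 | (Z)-3-iodobut-2-en-1-ol | OC/C=C(/C)I | intermediate
4 | (Z)-3-methylhexa-2,5-dien-1-ol | OC/C=C(/C)CC=C | intermediate
5 | ethyl (S)-4-chloro-3-hydroxybutanoate | CCOC(=O)C[C@H](O)CCl | starting material
6 | ethyl (S)-2-(oxiran-2-yl)acetate | CCOC(=O)C[C@H]1CO1 | intermediate
7 | ethyl (R)-3-hydroxy-5-methylhex-5-enoate | CCOC(=O)C[C@H](O)CC(C)=C | intermediate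
8 | (2Z)-3-methylhexa-2,5-dien-1-yl (3R)-3-hydroxy-5-methylhex-5-enoate | C=CC/C(C)=C\COC(=O)C[C@H](O)CC(C)=C | intermediate
9 | chelated dilithium dianion of 8 (enolate oxygen cis to C6) | [Li+].[Li+].C=CC/C(C)=C\CO/C([O-])=C/[C@H]([O-])CC(C)=C | intermediate (not isolated)
10 | (2R,3R)-3-hydroxy-5-methyl-2-[(3S)-3-methylhexa-1,5-dien-3-yl]hex-5-enoic acid | OC(=O)[C@H]([C@@](C)(CC=C)C=C)[C@H](O)CC(C)=C | intermediate
11 | 3,4,5-trimethoxybenzoyl chloride | COc1cc(cc(OC)c1OC)C(Cl)=O | starting material
12 | (2R,3R)-5-methyl-2-[(3S)-3-methylhexa-1,5-dien-3-yl]-3-[(3,4,5-trimethoxybenzoyl)oxy]hex-5-enoic acid | OC(=O)[C@H]([C@@](C)(CC=C)C=C)[C@H](OC(=O)c1cc(OC)c(OC)c(OC)c1)CC(C)=C | intermediate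
13 | acid chloride of 12 | ClC(=O)[C@H]([C@@](C)(CC=C)C=C)[C@H](OC(=O)c1cc(OC)c(OC)c(OC)c1)CC(C)=C | intermediate (not isolated)
14 | (4R,5R)-2,7-dimethyl-4-[(3S)-3-methylhexa-1,5-dien-3-yl]-3-oxooct-7-en-5-yl 3,4,5-trimethoxybenzoate | CC(C)C(=O)[C@H]([C@@](C)(CC=C)C=C)[C@H](OC(=O)c1cc(OC)c(OC)c(OC)c1)CC(C)=C | intermediate
15 | (1R,6S,7R)-6-ethenyl-3,6-dimethyl-7-(2-methylpropanoyl)cyclohept-3-en-1-yl 3,4,5-trimethoxybenzoate | CC(C)C(=O)[C@@H]1[C@](C)(C=C)CC=C(C)C[C@H]1OC(=O)c2cc(OC)c(OC)c(OC)c2 | intermediate
16 | (1R,6R,7R)-6-acetyl-3,6-dimethyl-7-(2-methylpropanoyl)cyclohept-3-en-1-yl 3,4,5-trimethoxybenzoate | CC(C)C(=O)[C@@H]1[C@](C)(C(C)=O)CC=C(C)C[C@H]1OC(=O)c2cc(OC)c(OC)c(OC)c2 | intermediate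
17 | lithium enolate of 16 (acetyl methyl) | [Li+].CC(C)C(=O)[C@@H]1[C@](C)(C([O-])=C)CC=C(C)C[C@H]1OC(=O)c2cc(OC)c(OC)c(OC)c2 | intermediate (not isolated)
18 | (3S,3aR,4R,8aR)-3-hydroxy-6,8a-dimethyl-1-oxo-3-(propan-2-yl)-1,2,3,3a,4,5,8,8a-octahydroazulen-4-yl 3,4,5-trimethoxybenzoate | O=C1C[C@](O)(C(C)C)[C@H]2[C@H](OC(=O)c3cc(OC)c(OC)c(OC)c3)CC(C)=CC[C@@]12C | intermediate
19 | (1S,3S,3aR,4R,8aR)-1,3-dihydroxy-6,8a-dimethyl-3-(propan-2-yl)-1,2,3,3a,4,5,8,8a-octahydroazulen-4-yl 3,4,5-trimethoxybenzoate | O[C@H]1C[C@](O)(C(C)C)[C@H]2[C@H](OC(=O)c3cc(OC)c(OC)c(OC)c3)CC(C)=CC[C@@]12C | intermediate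
20 | angelic acid, (2Z)-2-methylbut-2-enoic acid | C/C=C(/C)C(=O)O | starting material
21 | angelic 2,4,6-trichlorobenzoic anhydride | C/C=C(/C)C(=O)OC(=O)c1c(Cl)cc(Cl)cc1Cl | intermediate (not isolated)
22 | CNP0112256.1, (1S,3S,3aR,4R,8aR)-3-hydroxy-6,8a-dimethyl-1-[(2Z)-2-methylbut-2-enoyloxy]-3-(propan-2-yl)-1,2,3,3a,4,5,8,8a-octahydroazulen-4-yl 3,4,5-trimethoxybenzoate | C/C=C(/C)C(=O)O[C@H]1C[C@](O)(C(C)C)[C@H]2[C@H](OC(=O)c3cc(OC)c(OC)c(OC)c3)CC(C)=CC[C@@]12C | target

Total step count: 13. Longest linear sequence: 11 steps (steps 3–13 from 5; equally steps 1, 2 and 5–13 from 1).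

Steps most likely to fail

Step 11 (key aldol). The aldolate may revert by retro-aldol cleavage, enolisation at C5 may expel the C6 benzoate, the product may dehydrate to the cyclopentenone, or the benzoate may migrate onto the new tertiary alkoxide. Fallback: from 16, soft enolisation with TMSOTf and Et3N in CH2Cl2 at 0 °C should silylate only the acetyl group and give the trimethylsilyl enol ether F1. Treatment of F1 with TiCl4 in CH2Cl2 at −78 °C (intramolecular Mukaiyama aldol) should form the same C3–C4 bond through a titanium aldolate under non-basic conditions, and aqueous work-up returns to the route at 18.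

Step 12 (C2 reduction). Facial selectivity may be poor if the catalyst is mismatched with the bicyclic substrate, or if a boron species bound to the C4 hydroxyl delivers hydride to the hydroxyl face and gives the trans-1,3-diol. Fallback: from 18, reduction with SmI2 in THF/MeOH at 0 °C (chelation-controlled ketyl reduction of a β-hydroxy ketone). Samarium(III) should bridge the C4 oxygen and the ketyl oxygen on one face of the cyclopentane, so that protonation from the opposite face gives the cis-diol and the route is rejoined at 19 without a new intermediate.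

Step 13 (angeloylation). Acylation of the neopentyl C2 carbinol may be slow, and the angelate may isomerise to the tiglate during prolonged heating with amine. Fallback: from 19, DCC/DMAP esterification of the C2 hydroxyl with 2-(diphenoxyphosphoryl)propanoic acid should give the phosphonate ester F2. Ando olefination of F2 with acetaldehyde (NaI, DBU, THF, −78 to 0 °C) then builds the Z-trisubstituted olefin on the ester and arrives at 22.

Further compounds
F1 | step 11 | (1R,6R,7R)-3,6-dimethyl-7-(2-methylpropanoyl)-6-[1-(trimethylsilyloxy)ethenyl]cyclohept-3-en-1-yl 3,4,5-trimethoxybenzoate | CC(C)C(=O)[C@@H]1[C@](C)(C(=C)O[Si](C)(C)C)CC=C(C)C[C@H]1OC(=O)c2cc(OC)c(OC)c(OC)c2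
F0 | step 12 | none | none
F2 | step 13 | (1S,3S,3aR,4R,8aR)-1-{[2-(diphenoxyphosphoryl)propanoyl]oxy}-3-hydroxy-6,8a-dimethyl-3-(propan-2-yl)-1,2,3,3a,4,5,8,8a-octahydroazulen-4-yl 3,4,5-trimethoxybenzoate (epimer mixture at the phosphonate carbon) | CC(C(=O)O[C@H]1C[C@](O)(C(C)C)[C@H]2[C@H](OC(=O)c3cc(OC)c(OC)c(OC)c3)CC(C)=CC[C@@]12C)P(=O)(Oc1ccccc1)Oc1ccccc1
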